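**Retrosynthetic overview**
1. Target 17 ⇐ 16 ⇐ 15: the last two operations are MOM removal and methylation of the C7 hydroxyl; the C5 hydroxyl is held by the C4 carbonyl and stays free.
2. Feature used: in ring A the pair C6–C7 is a two-carbon acetate unit lying between C8 and C5. C8 can come from a C-methyl group and C5 from an ester carbon, both on a 4-pyranone that is ring C (O1, C2, C3, C4, C4a, C8a) and already bears ring B on C3.
3. Key disconnection: bonds C7–C8 and C5–C6 ⇒ pyranone ester 12 + N-methoxy-N-methylacetamide 13 (lateral metalation, acylation, Claisen closure of ring A).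
4. 12 ⇒ C-acetylated β-keto ester 10 + one carbon from DMF dimethyl acetal (ring C); 10 ⇒ arylacetic acid 6 + Meldrum's acid 7 + acetyl chloride.
5. Ring B ⇒ methyl (2,4-dihydroxyphenyl)acetate 1 by MOM protection, bromination at C5' and Stille prenylation with 4. Order of rings: B (bought), C (step 7), A (step 8).

Key step: step 8

Remark: the tetrahedral adduct of the Weinreb amide in step 8 is taken to break down in the flask once excess base is present, because β-elimination of the amide from the lateral carbanion gives the ketone enolate directly.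

**Route**

Step 1
Reactants: 1 methyl (2,4-dihydroxyphenyl)acetate
Product: 2 methyl [2,4-bis(methoxymethoxy)phenyl]acetate
Conditions: MOMCl, i-Pr2NEt, CH2Cl2, 0 °C to rt
Reagents that add atoms: chloromethyl methyl ether (MOMCl), COCCl
Why: Both phenols are O-alkylated by the chloromethyl ether under amine base (Williamson-type alkylation), which masks ring B for the later base and organometallic steps without touching the methyl ester.

Step 2
Reactants: 2 methyl [2,4-bis(methoxymethoxy)phenyl]acetate
Product: 3 methyl [5-bromo-2,4-bis(methoxymethoxy)phenyl]acetate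
Conditions: NBS, MeCN, 0 °C, dark
Reagents that add atoms: N-bromosuccinimide, O=C1CCC(=O)N1Br
Why: Electrophilic aromatic bromination should go to C5, the only position para to one alkoxy group and ortho to the other that is not flanked by two substituents, and NBS in acetonitrile releases no acid that would harm the MOM ethers.

Step 3
Reactants: 3 methyl [5-bromo-2,4-bis(methoxymethoxy)phenyl]acetate; 4 tributyl(3-methylbut-2-enyl)stannane
Product: 5 methyl [2,4-bis(methoxymethoxy)-5-(3-methylbut-2-enyl)phenyl]acetate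
Conditions: Pd(PPh3)4 (5 mol %), DMF, 100 °C
Reagents that add atoms: none
Why: Migita–Kosugi–Stille coupling of the aryl bromide with the allylic stannane should give the linear prenyl arene by reductive elimination at the less hindered allyl terminus, and the ester and MOM ethers are inert under these neutral conditions.

Step 4
Reactants: 5 methyl [2,4-bis(methoxymethoxy)-5-(3-methylbut-2-enyl)phenyl]acetate
Product: 6 [2,4-bis(methoxymethoxy)-5-(3-methylbut-2-enyl)phenyl]acetic acid
Conditions: LiOH·H2O, THF/MeOH/H2O, rt; then 1 M HCl to pH 4, 0 °C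
Reagents that add atoms: lithium hydroxide, [Li+].[OH-]
Why: Ester saponification; the MOM ethers and the trisubstituted alkene are stable to hydroxide, and acidification only to pH 4 in the cold spares the acetals.

Step 5
Reactants: 6 [2,4-bis(methoxymethoxy)-5-(3-methylbut-2-enyl)phenyl]acetic acid; 7 2,2-dimethyl-1,3-dioxane-4,6-dione (Meldrum's acid)
Product: 9 methyl 4-[2,4-bis(methoxymethoxy)-5-(3-methylbut-2-enyl)phenyl]-3-oxobutanoate, via acyl Meldrum's acid 8 (not isolated)
Conditions: DCC, DMAP, CH2Cl2, 0 °C to rt; then MeOH, 65 °C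
Reagents that add atoms: methanol, CO
Why: Carbodiimide-mediated C-acylation of Meldrum's acid followed by thermal methanolysis through the acylketene (loss of acetone and CO2) is the standard two-carbon homologation of an acid to a β-keto ester and stays close to neutral.

Step 6
Reactants: 9 methyl 4-[2,4-bis(methoxymethoxy)-5-(3-methylbut-2-enyl)phenyl]-3-oxobutanoate
Product: 10 methyl 2-acetyl-4-[2,4-bis(methoxymethoxy)-5-(3-methylbut-2-enyl)phenyl]-3-oxobutanoate
Conditions: AcCl, MgCl2, pyridine, CH2Cl2, 0 °C; aq. citric acid work-up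
Reagents that add atoms: acetyl chloride, CC(=O)Cl
Why: The magnesium chelate of the β-keto ester is C-acylated at C2 by acetyl chloride (soft-enolisation acylation of a 1,3-dicarbonyl compound with MgCl2 and pyridine), and pyridine takes up the HCl.

Step 7
Reactants: 10 methyl 2-acetyl-4-[2,4-bis(methoxymethoxy)-5-(3-methylbut-2-enyl)phenyl]-3-oxobutanoate
Product: 12 methyl 5-[2,4-bis(methoxymethoxy)-5-(3-methylbut-2-enyl)phenyl]-2-methyl-4-oxo-4H-pyran-3-carboxylate, via enaminone 11 (not isolated)
Conditions: Me2NCH(OMe)2, toluene, 80 °C; then AcOH, 50 °C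
Reagents that add atoms: N,N-dimethylformamide dimethyl acetal, COC(OC)N(C)C
Why: Aminomethylenation by the amide acetal should occur at the benzylic methylene, the most acidic position that still carries two hydrogens, and the enol oxygen of the acetyl group then adds to the enaminone carbon with loss of dimethylamine (6-endo addition–elimination), the known way from 2-acyl-1,3-dicarbonyl compounds to 4-pyranones.

Step 8
Reactants: 12 methyl 5-[2,4-bis(methoxymethoxy)-5-(3-methylbut-2-enyl)phenyl]-2-methyl-4-oxo-4H-pyran-3-carboxylate; 13 N-methoxy-N-methylacetamide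
Product: 15 3-[2,4-bis(methoxymethoxy)-5-(3-methylbut-2-enyl)phenyl]-5,7-dihydroxychromen-4-one, via methyl ketone 14 (not isolated)
Conditions: LiN(i-Pr)2 (LDA, 1.1 equiv), THF, −78 °C; 13 (1.2 equiv), −78 to −20 °C; LiN(i-Pr)2 (3 equiv), −78 to 0 °C; AcOH
Reagents that add atoms: none
Why: Proposed new method: lateral metalation of a 2-methyl-4-pyranone-3-carboxylate followed by acylation and Claisen closure has not been shown as a way to build ring A of a chromone; the closest known reaction type is the acylation of laterally lithiated ortho-toluate esters by Weinreb amides with Claisen closure to 1,3-dihydroxynaphthalenes. LiN(i-Pr)2 removes a proton from the pyranone C2 methyl group, which is vinylogous to both the C4 ketone and the C3 ester, and the dienolate adds through that carbon to Weinreb amide 13 (bond C7–C8 of the chromone); breakdown of the adduct gives methyl ketone 14 as its stabilised enolate. The second charge of base forms the dianion, whose terminal carbon attacks the neighbouring ester carbonyl in a 6-exo-trig Claisen condensation (bond C5–C6, ring A), and loss of methoxide followed by enolisation gives the aromatic 5,7-diol. No stereocentre is formed. The step needs deprotonation of the methyl group to win over addition of the base at the unsubstituted C6–H carbon of the pyranone (later C2 of the chromone) and over ortho-metalation beside the MOM ethers; the hindered, non-nucleophilic amide at −78 °C and the much higher acidity of the doubly activated methyl group secure this, and adding 13 before the extra base keeps the amide from being enolised.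

Step 9
Reactants: 15 3-[2,4-bis(methoxymethoxy)-5-(3-methylbut-2-enyl)phenyl]-5,7-dihydroxychromen-4-one
Product: 16 3-[2,4-bis(methoxymethoxy)-5-(3-methylbut-2-enyl)phenyl]-5-hydroxy-7-methoxychromen-4-one
Conditions: MeI (1.05 equiv), K2CO3, acetone, rt
Reagents that add atoms: iodomethane, CI
Why: Williamson methylation with one equivalent of iodomethane should take the more acidic, unchelated C7 hydroxyl, while the C5 hydroxyl is locked in a hydrogen bond to the C4 carbonyl.

Step 10
Reactants: 16 3-[2,4-bis(methoxymethoxy)-5-(3-methylbut-2-enyl)phenyl]-5-hydroxy-7-methoxychromen-4-one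
Product: 17 isopoegin B, 3-[2,4-dihydroxy-5-(3-methylbut-2-enyl)phenyl]-5-hydroxy-7-methoxychromen-4-one
Conditions: 3 M HCl, MeOH, 45 °C
Reagents that add atoms: none
Why: Acid-catalysed acetal exchange with methanol removes both MOM groups as dimethoxymethane, and the mild temperature should keep the prenyl group from adding to the neighbouring phenol.

**Compound list**
1 | methyl (2,4-dihydroxyphenyl)acetate | COC(=O)Cc1ccc(O)cc1O | starting material
2 | methyl [2,4-bis(methoxymethoxy)phenyl]acetate | COC(=O)Cc1ccc(OCOC)cc1OCOC | intermediate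
3 | methyl [5-bromo-2,4-bis(methoxymethoxy)phenyl]acetate | COC(=O)Cc1cc(Br)c(OCOC)cc1OCOC | intermediate
4 | tributyl(3-methylbut-2-enyl)stannane | CCCC[Sn](CCCC)(CCCC)CC=C(C)C | starting material
5 | methyl [2,4-bis(methoxymethoxy)-5-(3-methylbut-2-enyl)phenyl]acetate | COC(=O)Cc1cc(CC=C(C)C)c(OCOC)cc1OCOC | intermediate
6 | [2,4-bis(methoxymethoxy)-5-(3-methylbut-2-enyl)phenyl]acetic acid | OC(=O)Cc1cc(CC=C(C)C)c(OCOC)cc1OCOC | intermediate
7 | 2,2-dimethyl-1,3-dioxane-4,6-dione (Meldrum's acid) | CC1(C)OC(=O)CC(=O)O1 | starting material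
8 | 5-{2-[2,4-bis(methoxymethoxy)-5-(3-methylbut-2-enyl)phenyl]-1-hydroxyethylidene}-2,2-dimethyl-1,3-dioxane-4,6-dione (acyl Meldrum's acid) | CC1(C)OC(=O)C(=C(O)Cc2cc(CC=C(C)C)c(OCOC)cc2OCOC)C(=O)O1 | intermediate
9 | methyl 4-[2,4-bis(methoxymethoxy)-5-(3-methylbut-2-enyl)phenyl]-3-oxobutanoate | COC(=O)CC(=O)Cc1cc(CC=C(C)C)c(OCOC)cc1OCOC | intermediate
10 | methyl 2-acetyl-4-[2,4-bis(methoxymethoxy)-5-(3-methylbut-2-enyl)phenyl]-3-oxobutanoate | COC(=O)C(C(C)=O)C(=O)Cc1cc(CC=C(C)C)c(OCOC)cc1OCOC | intermediate
11 | methyl 2-acetyl-4-[2,4-bis(methoxymethoxy)-5-(3-methylbut-2-enyl)phenyl]-5-(dimethylamino)-3-oxopent-4-enoate (enaminone) | COC(=O)C(C(C)=O)C(=O)C(=CN(C)C)c1cc(CC=C(C)C)c(OCOC)cc1OCOC | intermediate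
12 | methyl 5-[2,4-bis(methoxymethoxy)-5-(3-methylbut-2-enyl)phenyl]-2-methyl-4-oxo-4H-pyran-3-carboxylate | COC(=O)c1c(C)occ(-c2cc(CC=C(C)C)c(OCOC)cc2OCOC)c1=O | intermediate
13 | N-methoxy-N-methylacetamide | CC(=O)N(C)OC | starting material
14 | methyl 5-[2,4-bis(methoxymethoxy)-5-(3-methylbut-2-enyl)phenyl]-4-oxo-2-(2-oxopropyl)-4H-pyran-3-carboxylate | COC(=O)c1c(CC(C)=O)occ(-c2cc(CC=C(C)C)c(OCOC)cc2OCOC)c1=O | intermediate
15 | 3-[2,4-bis(methoxymethoxy)-5-(3-methylbut-2-enyl)phenyl]-5,7-dihydroxychromen-4-one | Oc1cc(O)c2c(=O)c(-c3cc(CC=C(C)C)c(OCOC)cc3OCOC)coc2c1 | intermediate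
16 | 3-[2,4-bis(methoxymethoxy)-5-(3-methylbut-2-enyl)phenyl]-5-hydroxy-7-methoxychromen-4-one | COc1cc(O)c2c(=O)c(-c3cc(CC=C(C)C)c(OCOC)cc3OCOC)coc2c1 | intermediate
17 | isopoegin B, 3-[2,4-dihydroxy-5-(3-methylbut-2-enyl)phenyl]-5-hydroxy-7-methoxychromen-4-one | COc1cc(O)c2c(=O)c(-c3cc(CC=C(C)C)c(O)cc3O)coc2c1 | target

**Count**
Total steps: 10. Longest linear sequence: 10 steps (1 to 17).

**Steps most likely to fail**

Step 8 (proposed new method). What may go wrong:
- the stabilised dienolate of 12 may add too slowly to the Weinreb amide;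
- the amide may be enolised instead of attacked;
- the base may add at the unsubstituted C6–H carbon and open the pyranone;
- the Claisen closure may stall at the stage of ketone 14.

The fallback uses known chemistry and takes ring A from a resorcinol instead of building it. It sets out from acid 6 and comes back to the route at target 17. Acid 6 is coupled with N,O-dimethylhydroxylamine hydrochloride by 1,1'-carbonyldiimidazole to N-methoxy-N-methyl-2-[2,4-bis(methoxymethoxy)-5-(3-methylbut-2-enyl)phenyl]acetamide F1. Bought 5-methoxyresorcinol (COc1cc(O)cc(O)c1) is protected with MOMCl and i-Pr2NEt as 1-methoxy-3,5-bis(methoxymethoxy)benzene F2. n-BuLi in THF at 0 °C should metalate F2 between the two MOM ethers to [4-methoxy-2,6-bis(methoxymethoxy)phenyl]lithium F3. Addition of F3 to F1 at −78 °C (Weinreb ketone synthesis, NH4Cl quench) should give the deoxybenzoin 1-[4-methoxy-2,6-bis(methoxymethoxy)phenyl]-2-[2,4-bis(methoxymethoxy)-5-(3-methylbut-2-enyl)phenyl]ethanone F4. One MOM ether beside the ketone is cleaved with carbonyl assistance (I2, MeOH, rt) to 1-[2-hydroxy-4-methoxy-6-(methoxymethoxy)phenyl]-2-[2,4-bis(methoxymethoxy)-5-(3-methylbut-2-enyl)phenyl]ethanone F5. N,N-dimethylformamide dimethyl acetal then closes ring C in the classical deoxybenzoin manner to 3-[2,4-bis(methoxymethoxy)-5-(3-methylbut-2-enyl)phenyl]-7-methoxy-5-(methoxymethoxy)chromen-4-one F6. Under the conditions of step 10, F6 should lose its three MOM groups and give 17.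

Step 7. What may go wrong:
- condensation at the acetyl methyl group instead of the benzylic methylene;
- O-methylation of the acidic enol by the amide acetal;
- retro-Claisen loss of the acetyl group.

The fallback brings in the ring carbon before the tricarbonyl is assembled, so that no choice of site remains. It sets out from ester 5 and comes back at pyranone 12. Ester 5 is formylated (HCO2Me, NaH, THF) to methyl 2-[2,4-bis(methoxymethoxy)-5-(3-methylbut-2-enyl)phenyl]-3-hydroxyprop-2-enoate F7. O-methylation (MeI, K2CO3, DMF) gives methyl 2-[2,4-bis(methoxymethoxy)-5-(3-methylbut-2-enyl)phenyl]-3-methoxyprop-2-enoate F8. Saponification with LiOH gives 2-[2,4-bis(methoxymethoxy)-5-(3-methylbut-2-enyl)phenyl]-3-methoxyprop-2-enoic acid F9. 1-Chloro-N,N,2-trimethylprop-1-en-1-amine converts F9 under neutral conditions into 2-[2,4-bis(methoxymethoxy)-5-(3-methylbut-2-enyl)phenyl]-3-methoxyprop-2-enoyl chloride F10. C-acylation of methyl acetoacetate with F10 (MgCl2, pyridine) should give methyl 2-acetyl-4-[2,4-bis(methoxymethoxy)-5-(3-methylbut-2-enyl)phenyl]-5-methoxy-3-oxopent-4-enoate F11. The acetyl enol oxygen of F11 displaces methoxide by addition–elimination and closes the ring to 12.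

Step 3. What may go wrong:
- transfer of the prenyl group through its tertiary end, which gives the 1,1-dimethylallyl isomer;
- slow oxidative addition into the electron-rich bromide, with loss of stannane by protodestannylation.

The fallback sets out from bromide 3 and comes back at 5. Stille coupling of 3 with allyltributylstannane (Pd(PPh3)4, DMF), which has no regiochemical choice, gives methyl [5-allyl-2,4-bis(methoxymethoxy)phenyl]acetate F12. Cross-metathesis of F12 with excess 2-methylbut-2-ene and the second-generation Grubbs catalyst RuCl2(H2IMes)(PCy3)(=CHPh) in CH2Cl2 should give 5.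

**Further compounds**
F1 | step 8 | N-methoxy-N-methyl-2-[2,4-bis(methoxymethoxy)-5-(3-methylbut-2-enyl)phenyl]acetamide | CON(C)C(=O)Cc1cc(CC=C(C)C)c(OCOC)cc1OCOC
F2 | step 8 | 1-methoxy-3,5-bis(methoxymethoxy)benzene | COCOc1cc(OC)cc(OCOC)c1
F3 | step 8 | [4-methoxy-2,6-bis(methoxymethoxy)phenyl]lithium | [Li]c1c(OCOC)cc(OC)cc1OCOC
F4 | step 8 | 1-[4-methoxy-2,6-bis(methoxymethoxy)phenyl]-2-[2,4-bis(methoxymethoxy)-5-(3-methylbut-2-enyl)phenyl]ethanone | COCOc1cc(OC)cc(OCOC)c1C(=O)Cc1cc(CC=C(C)C)c(OCOC)cc1OCOC
F5 | step 8 | 1-[2-hydroxy-4-methoxy-6-(methoxymethoxy)phenyl]-2-[2,4-bis(methoxymethoxy)-5-(3-methylbut-2-enyl)phenyl]ethanone | COCOc1cc(OC)cc(O)c1C(=O)Cc1cc(CC=C(C)C)c(OCOC)cc1OCOC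
F6 | step 8 | 3-[2,4-bis(methoxymethoxy)-5-(3-methylbut-2-enyl)phenyl]-7-methoxy-5-(methoxymethoxy)chromen-4-one | COCOc1cc(OC)cc2occ(-c3cc(CC=C(C)C)c(OCOC)cc3OCOC)c(=O)c12
F7 | step 7 | methyl 2-[2,4-bis(methoxymethoxy)-5-(3-methylbut-2-enyl)phenyl]-3-hydroxyprop-2-enoate | COC(=O)C(=CO)c1cc(CC=C(C)C)c(OCOC)cc1OCOC
F8 | step 7 | methyl 2-[2,4-bis(methoxymethoxy)-5-(3-methylbut-2-enyl)phenyl]-3-methoxyprop-2-enoate | COC=C(C(=O)OC)c1cc(CC=C(C)C)c(OCOC)cc1OCOC
F9 | step 7 | 2-[2,4-bis(methoxymethoxy)-5-(3-methylbut-2-enyl)phenyl]-3-methoxyprop-2-enoic acid | COC=C(C(O)=O)c1cc(CC=C(C)C)c(OCOC)cc1OCOC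
F10 | step 7 | 2-[2,4-bis(methoxymethoxy)-5-(3-methylbut-2-enyl)phenyl]-3-methoxyprop-2-enoyl chloride | COC=C(C(Cl)=O)c1cc(CC=C(C)C)c(OCOC)cc1OCOC
F11 | step 7 | methyl 2-acetyl-4-[2,4-bis(methoxymethoxy)-5-(3-methylbut-2-enyl)phenyl]-5-methoxy-3-oxopent-4-enoate | COC=C(C(=O)C(C(C)=O)C(=O)OC)c1cc(CC=C(C)C)c(OCOC)cc1OCOC
F12 | step 3 | methyl [5-allyl-2,4-bis(methoxymethoxy)phenyl]acetate | COC(=O)Cc1cc(CC=C)c(OCOC)cc1OCOC
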